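The constants describe a catalyst that holds each substrate in a fast balance, a pre-equilibrium. At −20 °C, bound left-handed substrate falls off at 8.73 min⁻¹, faster than it turns over even at saturated reagent, 0.407 min⁻¹.

    free catalyst + left-handed substrate ⇌ catalyst intermediate A (K1 = 71 M⁻¹, k1 = 620 M⁻¹ min⁻¹, Ea1 = 43.0 kJ mol⁻¹, ΔH1 = −42.0 kJ mol⁻¹)
    free catalyst → spent catalyst (k2 = 3.2 × 10⁻⁴ min⁻¹, Ea2 = 86.0 kJ mol⁻¹)
    free catalyst + right-handed substrate ⇌ catalyst intermediate B (K3 = 57 M⁻¹, k3 = 3800 M⁻¹ min⁻¹, Ea3 = 37.0 kJ mol⁻¹, ΔH3 = −74.0 kJ mol⁻¹)
    2 reagent → self-condensation product (k4 = 0.46 M⁻¹ min⁻¹, Ea4 = 52.0 kJ mol⁻¹)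
    gas ⇌ reagent, rate k5*(csat - [reagent]) (k5 = 0.0048 min⁻¹, csat = 0.59 mM)
    reagent + catalyst intermediate A → free catalyst + left-handed product (k6 = 690 M⁻¹ min⁻¹, Ea6 = 44.0 kJ mol⁻¹)
    reagent + catalyst intermediate B → free catalyst + right-handed product (k7 = 330 M⁻¹ min⁻¹, Ea7 = 49.0 kJ mol⁻¹)
    (constants at −20 °C)

| flask | left-handed substrate | gas | free catalyst | right-handed substrate | temperature | time |
|---|---|---|---|---|---|---|
| beta | 0.010 M | 0.59 mM (held) | 0.2 mol% | 0.010 M | −40 °C | 25 d |
| eta | 0.010 M | 0.59 mM (held) | 0.2 mol% | 0.010 M | −20 °C | 25 d |
| delta | 0.010 M | 0.59 mM (held) | 0.2 mol% | 0.010 M | 0 °C | 25 d |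

- free catalyst is single-handed; left-handed substrate and right-handed substrate are mirror images of each other, charged as a racemate, each of them at the stated concentration
- for a step with 2 of a species take k times the square, and two of it per event
- at the start none of reagent is dissolved
- constants are those at −20 °C; use the activation energies and enthalpies for any other temperature

* the flask with the highest amount of left-handed product, in percent of the left-handed substrate and right-handed substrate together charged ("all alike" if they lie within 1.5 percentage points) (beta / eta / delta / all alike)
* final left-handed product, as a percentage of the left-handed substrate and right-handed substrate together charged, in beta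
* final left-handed product, as a percentage of the left-handed substrate and right-handed substrate together charged, in eta
* final left-handed product, as a percentage of the left-handed substrate and right-handed substrate together charged, in delta

I followed one rate, the fall per minute of the logarithm of the left-handed substrate. That speed is the turnover constant times the binding constant times reagent times free catalyst, and free catalyst dies at its own constant times the same free catalyst. The free catalyst therefore cancels in the ratio, so the share of catalyst held bound drops out, while the binding constant of the left-handed substrate stays as a factor: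

reach = turnover constant × binding constant × reagent × catalyst charge / death constant

With a charge of 2.00 × 10⁻⁵ M and saturated reagent, eta gives 1.81. The working rounds draw reagent at 0.00595 min⁻¹ at the start, against dissolving at 0.0048 min⁻¹. Reagent thus sags and recovers as the catalyst dies, and averaged over the catalyst's life this is a factor 0.651. That leaves 1.18, which I carried as the reach: the natural logarithm of the fall of left-handed substrate over the catalyst's whole life.

Temperature moves the reach through 84.0 kJ mol⁻¹. Holding the reagent factor, I got 0.0633 in delta and 36.0 in beta. The product is half the charge times one minus the exponential of minus the reach, so eta gives 34.6% and delta 3.06%.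

In beta, substrate binding slows the rate as well, by a bound-to-free ratio 15.6. The speed with unbound catalyst and saturated reagent is 5.33 × 10⁻⁴ min⁻¹, and reagent stands at a factor 0.803. Over 25 d the accumulated logarithm is 15.4, which is less than the reach, so in beta time is the cap. Integrating, with x the fraction left:

ln(1/x) + ratio × (1 − x) = accumulated logarithm

Putting the logarithm at 2.3 gives 42.1% in beta. My ranking gave beta.

The forecast named beta, with 49.9%, 43% and 3.6%, on the ground that “Gas supply limits the reagent while the high-activation-energy catalyst death speeds up far faster on warming”. Its figures stand above mine.

The simulation gave 43.3% in beta, 33.7% in eta and 1.54% in delta, with beta highest; the forecast's beta figure is what comes with every back reaction left out. At 25.0 d, beta held 5.34% spent catalyst with 13% of its left-handed substrate remaining, while eta held 99.9% spent catalyst with 33% remaining. The logarithm of the fall in eta reads 1.11, against the reach of 1.18.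

For the flask at −15 °C, the reach is 0.543, which gives 20.9%. The simulation gave 18.4%.

The numbers of this flask were chosen freely; the rest is arithmetic.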